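**Plan**

1. Retrosynthesis: the ester bond O3'–C(=O) is cut first, then the C3–O bond (back to a C2=C3 enol ether, a 4H-chromene), then C3–C4 and O1–C8a together. This leaves a ring-B aryl methyl ketone and a ring-A 2-bromobenzyl bromide.
2. Enabling feature: C3 lies between the benzylic C4 on ring A and C2, whose oxygen O1 is bonded to C8a, the ring-A carbon ortho to C4a. Ring A carrying C4–Br and C8a–Br is therefore a 1,3-dielectrophile, and the ketone unit O1=C2–C3H3 is, as its enolate, a 1,3-C,O-dinucleophile. Their formal [3+3] union closes ring C and leaves the C2=C3 enol ether.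
3. Forward: ring-A piece 5 (4 steps from 5-bromoresorcinol) and ring-B ketone 10 (4 steps from methyl gallate) are joined in step 9, which closes ring C. Hydroboration, MOM removal, galloylation at O3' and global hydrogenolysis follow.
4. Stereochemistry: C2 and C3 are both set in step 10 by syn addition of IpcBH2 [from (+)-α-pinene] across C2=C3 (boron on C3, hydrogen on C2). Syn addition fixes 2,3-trans, the reagent fixes the (2R,3S) sense, and no later step touches either centre.
5. Protecting groups: benzyl ethers and a diphenylmethylene ketal on O4'/O5' fall together in the last step; MOM on O3' is the one orthogonal group and marks the galloylation site.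

Key step: step 9

Assumption: the sense of induction of IpcBH2 on the 2-aryl-4H-chromene is taken to be that known for 1-arylcycloalkenes, and bromide 5 is used crude directly after its preparation.

**Route**

Step 1
Reactants: 1 5-bromoresorcinol
Product: 2 1,3-bis(benzyloxy)-5-bromobenzene
Conditions: BnBr, K2CO3, DMF, 60 °C
Reagents that add atoms: benzyl bromide, BrCc1ccccc1
Why: Williamson ether synthesis on both phenols should proceed cleanly, and no stereocentre is involved.

Step 2
Reactants: 2 1,3-bis(benzyloxy)-5-bromobenzene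
Product: 3 2,4-bis(benzyloxy)-6-bromobenzaldehyde
Conditions: POCl3, DMF, 0 → 70 °C; then aq NaOAc
Reagents that add atoms: N,N-dimethylformamide, CN(C)C=O; water, O
Why: Vilsmeier–Haack formylation should take place para to one benzyloxy group and ortho to the other, at the C–H next to bromine and not at the more hindered C–H between the two ether groups, as is known for 1-bromo-3,5-dimethoxybenzene.

Step 3
Reactants: 3 2,4-bis(benzyloxy)-6-bromobenzaldehyde
Product: 4 [2,4-bis(benzyloxy)-6-bromophenyl]methanol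
Conditions: NaBH4, THF/MeOH, 0 °C
Reagents that add atoms: none
Why: Hydride reduction of the aryl aldehyde should leave the aryl bromide and the benzyl ethers untouched.

Step 4
Reactants: 4 [2,4-bis(benzyloxy)-6-bromophenyl]methanol
Product: 5 1,5-bis(benzyloxy)-3-bromo-2-(bromomethyl)benzene
Conditions: PBr3, Et2O, 0 °C
Reagents that add atoms: phosphorus tribromide, BrP(Br)Br
Why: Conversion of the benzylic alcohol to the bromide through its phosphite ester should be fast for this electron-rich benzyl system, and the labile product is carried on at once.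

Step 5
Reactants: 6 methyl gallate
Product: 7 methyl 7-hydroxy-2,2-diphenyl-1,3-benzodioxole-5-carboxylate
Conditions: Ph2CCl2, neat, 175 °C
Reagents that add atoms: dichlorodiphenylmethane, ClC(Cl)(c1ccccc1)c1ccccc1
Why: Ketalisation of two adjacent phenols by the gem-dichloride can only bridge a vicinal pair, so one terminal phenol (the later O3') should stay free and be differentiated from O4'/O5'.

Step 6
Reactants: 7 methyl 7-hydroxy-2,2-diphenyl-1,3-benzodioxole-5-carboxylate
Product: 8 methyl 7-(methoxymethoxy)-2,2-diphenyl-1,3-benzodioxole-5-carboxylate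
Conditions: MOMCl, i-Pr2NEt, CH2Cl2, 0 °C → rt
Reagents that add atoms: chloromethyl methyl ether, COCCl
Why: O-Alkylation of the remaining phenol gives a base-stable acetal that should survive every organometallic and basic step up to step 11.

Step 7
Reactants: 8 methyl 7-(methoxymethoxy)-2,2-diphenyl-1,3-benzodioxole-5-carboxylate
Product: 9 N-methoxy-N-methyl-7-(methoxymethoxy)-2,2-diphenyl-1,3-benzodioxole-5-carboxamide
Conditions: MeNH(OMe)·HCl, i-PrMgCl, THF, −20 °C
Reagents that add atoms: N,O-dimethylhydroxylamine hydrochloride, CNOC.Cl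
Why: Aminolysis of the ester by the chloromagnesium amide of N,O-dimethylhydroxylamine (Weinreb amide formation) should be direct and leave the acetal and ketal intact.

Step 8
Reactants: 9 N-methoxy-N-methyl-7-(methoxymethoxy)-2,2-diphenyl-1,3-benzodioxole-5-carboxamide
Product: 10 1-[7-(methoxymethoxy)-2,2-diphenyl-1,3-benzodioxol-5-yl]ethan-1-one
Conditions: MeMgBr, THF, 0 °C; aq NH4Cl
Reagents that add atoms: methylmagnesium bromide, C[Mg]Br
Why: Weinreb ketone synthesis should stop at the methyl ketone because the chelated tetrahedral intermediate persists until work-up.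

Step 9
Reactants: 10 1-[7-(methoxymethoxy)-2,2-diphenyl-1,3-benzodioxol-5-yl]ethan-1-one; 5 1,5-bis(benzyloxy)-3-bromo-2-(bromomethyl)benzene
Product: 13 5,7-bis(benzyloxy)-2-[7-(methoxymethoxy)-2,2-diphenyl-1,3-benzodioxol-5-yl]-4H-chromene, via lithium enolate 11 (not isolated), via bromo ketone 12 (not isolated)
Conditions: LiN(SiMe3)2, THF, −78 °C; 5, −78 → 0 °C; then NaOt-Bu, CuI (10 mol%), 3,4,7,8-tetramethyl-1,10-phenanthroline (20 mol%), toluene, 100 °C (THF distilled out)
Reagents that add atoms: none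
Why: The lithium enolate 11 displaces the benzylic bromide of 5 (SN2) and forms C3–C4; NaOt-Bu then enolises the new ketone 12 at its only α-CH2 (C3), monovalent copper bound to the enolate oxygen inserts into the C8a–Br bond, and C–O reductive elimination forms O1–C8a. The closest known reactions are the copper-catalysed domino C-benzylation/O-arylation of 1,3-dicarbonyl compounds with 2-bromobenzyl bromides to 4H-chromenes and the copper-catalysed intramolecular O-arylation of ketone enolates that gives benzofurans. Ring C is closed in the second event as a six-membered ring by intramolecular O-arylation (6-exo attack of O1 on C8a), the first event being intermolecular. No stereocentre is formed; the C2=C3 enol ether is kept as the handle for step 10. The selectivities needed are C- over O-alkylation and mono- over dialkylation (lithium enolate, low temperature, slight excess of 10), benzylic over aryl bromide in the first event (the aryl bromide is inert to the enolate without copper), and O- over C-arylation in the second (C-arylation at C3 would need a four-membered ring).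

Step 10
Reactants: 13 5,7-bis(benzyloxy)-2-[7-(methoxymethoxy)-2,2-diphenyl-1,3-benzodioxol-5-yl]-4H-chromene
Product: 15 (2R,3S)-5,7-bis(benzyloxy)-2-[7-(methoxymethoxy)-2,2-diphenyl-1,3-benzodioxol-5-yl]-3,4-dihydro-2H-chromen-3-ol, via C3-borane 14 (not isolated)
Conditions: IpcBH2 [from (+)-α-pinene], THF, −25 → 0 °C; then NaOH (aq), H2O2, 0 °C
Reagents that add atoms: hydrogen peroxide, OO
Why: In this asymmetric hydroboration–oxidation boron should add to C3 (β to O1 and to the aryl group) and hydrogen to C2 from the same face, so that after C–B oxidation with retention the 3-OH is trans to the 2-aryl group, while the isopinocampheyl group selects the face, (2R,3S) being expected by analogy with 1-arylcycloalkenes, which give (1S,2R)-trans-2-arylcycloalkanols with this reagent.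

Step 11
Reactants: 15 (2R,3S)-5,7-bis(benzyloxy)-2-[7-(methoxymethoxy)-2,2-diphenyl-1,3-benzodioxol-5-yl]-3,4-dihydro-2H-chromen-3-ol
Product: 16 (2R,3S)-5,7-bis(benzyloxy)-2-(7-hydroxy-2,2-diphenyl-1,3-benzodioxol-5-yl)-3,4-dihydro-2H-chromen-3-ol
Conditions: NaHSO4·SiO2, CH2Cl2, rt
Reagents that add atoms: none
Why: Mild heterogeneous acid hydrolysis of the phenolic MOM acetal should be selective over the benzyl ethers, the diaryl ketal and the benzylic C2–O1 bond, so neither stereocentre is disturbed.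

Step 12
Reactants: 17 3,4,5-tris(benzyloxy)benzoic acid
Product: 18 3,4,5-tris(benzyloxy)benzoyl chloride
Conditions: (COCl)2, DMF (cat.), CH2Cl2, 0 °C → rt
Reagents that add atoms: oxalyl chloride, O=C(Cl)C(Cl)=O
Why: Acid chloride formation through the chloroiminium (Vilsmeier-type) activation should be quantitative, and the chloride is used crude.

Step 13
Reactants: 16 (2R,3S)-5,7-bis(benzyloxy)-2-(7-hydroxy-2,2-diphenyl-1,3-benzodioxol-5-yl)-3,4-dihydro-2H-chromen-3-ol; 18 3,4,5-tris(benzyloxy)benzoyl chloride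
Product: 19 6-[(2R,3S)-5,7-bis(benzyloxy)-3-hydroxy-3,4-dihydro-2H-chromen-2-yl]-2,2-diphenyl-1,3-benzodioxol-4-yl 3,4,5-tris(benzyloxy)benzoate
Conditions: Et3N, CH2Cl2, −20 → 0 °C
Reagents that add atoms: none
Why: In this Schotten–Baumann-type acylation without an acyl-transfer catalyst the phenol, present as its ammonium phenoxide, should react far faster than the hindered secondary C3 alcohol, so the ester is placed on O3' only.

Step 14
Reactants: 19 6-[(2R,3S)-5,7-bis(benzyloxy)-3-hydroxy-3,4-dihydro-2H-chromen-2-yl]-2,2-diphenyl-1,3-benzodioxol-4-yl 3,4,5-tris(benzyloxy)benzoate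
Product: 20 gallocatechin 3'-O-gallate, 2,3-dihydroxy-5-[(2R,3S)-3,5,7-trihydroxy-3,4-dihydro-2H-chromen-2-yl]phenyl 3,4,5-trihydroxybenzoate
Conditions: H2 (1 atm), Pd(OH)2/C, THF/EtOAc, rt
Reagents that add atoms: none
Why: Neutral hydrogenolysis should remove the five O-benzyl groups and the diphenylmethylene ketal while leaving the aryl ester and the benzylic C2–O1 bond of the flavan, as is usual for benzylated catechin gallates; no alcohol solvent is used so that the aryl ester is not transesterified.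

**Compound list**

1 | 5-bromoresorcinol | Oc1cc(O)cc(Br)c1 | starting material
2 | 1,3-bis(benzyloxy)-5-bromobenzene | Brc1cc(OCc2ccccc2)cc(OCc2ccccc2)c1 | intermediate
3 | 2,4-bis(benzyloxy)-6-bromobenzaldehyde | O=Cc1c(Br)cc(OCc2ccccc2)cc1OCc1ccccc1 | intermediate
4 | [2,4-bis(benzyloxy)-6-bromophenyl]methanol | OCc1c(Br)cc(OCc2ccccc2)cc1OCc1ccccc1 | intermediate
5 | 1,5-bis(benzyloxy)-3-bromo-2-(bromomethyl)benzene | BrCc1c(Br)cc(OCc2ccccc2)cc1OCc1ccccc1 | intermediate
6 | methyl gallate | COC(=O)c1cc(O)c(O)c(O)c1 | starting material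
7 | methyl 7-hydroxy-2,2-diphenyl-1,3-benzodioxole-5-carboxylate | COC(=O)c1cc(O)c2OC(c3ccccc3)(c3ccccc3)Oc2c1 | intermediate
8 | methyl 7-(methoxymethoxy)-2,2-diphenyl-1,3-benzodioxole-5-carboxylate | COC(=O)c1cc(OCOC)c2OC(c3ccccc3)(c3ccccc3)Oc2c1 | intermediate
9 | N-methoxy-N-methyl-7-(methoxymethoxy)-2,2-diphenyl-1,3-benzodioxole-5-carboxamide | CON(C)C(=O)c1cc(OCOC)c2OC(c3ccccc3)(c3ccccc3)Oc2c1 | intermediate
10 | 1-[7-(methoxymethoxy)-2,2-diphenyl-1,3-benzodioxol-5-yl]ethan-1-one | CC(=O)c1cc(OCOC)c2OC(c3ccccc3)(c3ccccc3)Oc2c1 | intermediate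
11 | lithium enolate of 10 (not isolated) | [Li]OC(=C)c1cc(OCOC)c2OC(c3ccccc3)(c3ccccc3)Oc2c1 | intermediate
12 | 3-[2,4-bis(benzyloxy)-6-bromophenyl]-1-[7-(methoxymethoxy)-2,2-diphenyl-1,3-benzodioxol-5-yl]propan-1-one (not isolated) | O=C(CCc1c(Br)cc(OCc2ccccc2)cc1OCc1ccccc1)c1cc(OCOC)c2OC(c3ccccc3)(c3ccccc3)Oc2c1 | intermediate
13 | 5,7-bis(benzyloxy)-2-[7-(methoxymethoxy)-2,2-diphenyl-1,3-benzodioxol-5-yl]-4H-chromene | COCOc1cc(C2=CCc3c(OCc4ccccc4)cc(OCc4ccccc4)cc3O2)cc2OC(c3ccccc3)(c3ccccc3)Oc12 | intermediate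
14 | isopinocampheyl borane carrying the flavan on boron through C3, boron cis to H2 and trans to the 2-aryl group (not isolated) | C[C@H]1[C@H](B[C@H]3Cc4c(OCc5ccccc5)cc(OCc5ccccc5)cc4O[C@@H]3c3cc(OCOC)c4OC(c5ccccc5)(c5ccccc5)Oc4c3)C[C@@H]2C[C@H]1C2(C)C | intermediate
15 | (2R,3S)-5,7-bis(benzyloxy)-2-[7-(methoxymethoxy)-2,2-diphenyl-1,3-benzodioxol-5-yl]-3,4-dihydro-2H-chromen-3-ol | COCOc1cc([C@H]2Oc3cc(OCc4ccccc4)cc(OCc4ccccc4)c3C[C@@H]2O)cc2OC(c3ccccc3)(c3ccccc3)Oc12 | intermediate
16 | (2R,3S)-5,7-bis(benzyloxy)-2-(7-hydroxy-2,2-diphenyl-1,3-benzodioxol-5-yl)-3,4-dihydro-2H-chromen-3-ol | Oc1cc([C@H]2Oc3cc(OCc4ccccc4)cc(OCc4ccccc4)c3C[C@@H]2O)cc2OC(c3ccccc3)(c3ccccc3)Oc12 | intermediate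
17 | 3,4,5-tris(benzyloxy)benzoic acid | OC(=O)c1cc(OCc2ccccc2)c(OCc2ccccc2)c(OCc2ccccc2)c1 | starting material
18 | 3,4,5-tris(benzyloxy)benzoyl chloride | ClC(=O)c1cc(OCc2ccccc2)c(OCc2ccccc2)c(OCc2ccccc2)c1 | intermediate
19 | 6-[(2R,3S)-5,7-bis(benzyloxy)-3-hydroxy-3,4-dihydro-2H-chromen-2-yl]-2,2-diphenyl-1,3-benzodioxol-4-yl 3,4,5-tris(benzyloxy)benzoate | O=C(Oc1cc([C@H]2Oc3cc(OCc4ccccc4)cc(OCc4ccccc4)c3C[C@@H]2O)cc2OC(c3ccccc3)(c3ccccc3)Oc12)c1cc(OCc2ccccc2)c(OCc2ccccc2)c(OCc2ccccc2)c1 | intermediate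
20 | gallocatechin 3'-O-gallate, (2R,3S) | O=C(Oc1cc([C@H]2Oc3cc(O)cc(O)c3C[C@@H]2O)cc(O)c1O)c1cc(O)c(O)c(O)c1 | target

**Totals**

Total step count: 14. Longest linear sequence: 9 steps (steps 5, 6, 7, 8, 9, 10, 11, 13, 14, from methyl gallate).

**Steps most likely to fail**

1. Step 10. The hydroboration may show incomplete facial selectivity, or the opposite sense, on this new enol ether, and the β-aryloxy borane may lose the ring aryloxide by base-induced elimination during oxidation, which opens ring C.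
   Fallback: it sets out from Weinreb amide 9 (with bromide 5 and acid chloride 18) and comes back to the route at 20. The two stereocentres are made one after the other.
   - Addition of (diphenylmethoxy)methyllithium (from tributyl[(diphenylmethoxy)methyl]stannane and n-BuLi, THF, −78 °C) to 9 should give the protected hydroxy ketone 2-(diphenylmethoxy)-1-aryl-ethanone F1.
   - Enantioselective phase-transfer benzylation of F1 with 5 (cinchonidine-derived N-(2,3,4-trifluorobenzyl)hydrocinchonidinium bromide, CsOH·H2O, CH2Cl2/hexane, −35 °C) should set C3 and give the (S)-α-(diphenylmethoxy) ketone F2.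
   - Chelation-controlled reduction with Zn(BH4)2 (Et2O, −20 °C) should give the anti (1R,2S) alcohol F3.
   - Intramolecular C–O coupling (Pd(OAc)2, 2-(di-tert-butylphosphino)-1,1′-binaphthyl, Cs2CO3, toluene, 80 °C) should close ring C to the 3-O-diphenylmethyl flavan F4.
   - NaHSO4·SiO2 should free the 3'-phenol F5, and 18 with Et3N and DMAP should give the 3-O-diphenylmethyl gallate F6, with no competing alcohol present.
   - Hydrogenolysis (H2, Pd(OH)2/C) should remove the benzyl, diphenylmethyl and diphenylmethylene groups together and give 20.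

2. Step 9. The labile benzylic bromide may be consumed by dialkylation or self-condensation, and the copper-mediated O-arylation of a simple ketone enolate may be slow or accompanied by base-induced shift of the double bond.
   Fallback: it sets out from ketone 10 and aldehyde 3 and comes back at 13. Claisen–Schmidt condensation (KOH, EtOH/THF) should give the (E)-chalcone F7. Conjugate reduction with catalytic [(Ph3P)CuH]6 and polymethylhydrosiloxane should give the saturated bromo ketone 12, now isolated. Intramolecular enolate O-arylation with Pd2(dba)3, bis[2-(diphenylphosphino)phenyl] ether and Cs2CO3 in toluene at 100 °C should close ring C to 13.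

3. Step 13. Chemoselectivity between the phenol and the secondary C3 alcohol may be lost, giving the bis-ester or the wrong ester.
   Fallback: it sets out from 15 and comes back at 19. Silylation (TBSOTf, 2,6-lutidine) should give the 3-O-TBS ether F8. MOM cleavage with TMSOTf and 2,2′-bipyridyl followed by water should give the 3-O-TBS phenol F9. Acylation with 18 (Et3N, DMAP) should give the 3-O-TBS gallate F10, and HF·pyridine in THF should remove the silyl group to give 19.

Further compounds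
F1 | step 10 | 2-(diphenylmethoxy)-1-[7-(methoxymethoxy)-2,2-diphenyl-1,3-benzodioxol-5-yl]ethan-1-one | O=C(COC(c1ccccc1)c1ccccc1)c1cc(OCOC)c2OC(c3ccccc3)(c3ccccc3)Oc2c1
F2 | step 10 | (2S)-3-[2,4-bis(benzyloxy)-6-bromophenyl]-2-(diphenylmethoxy)-1-[7-(methoxymethoxy)-2,2-diphenyl-1,3-benzodioxol-5-yl]propan-1-one | O=C([C@H](Cc1c(Br)cc(OCc2ccccc2)cc1OCc1ccccc1)OC(c1ccccc1)c1ccccc1)c1cc(OCOC)c2OC(c3ccccc3)(c3ccccc3)Oc2c1
F3 | step 10 | (1R,2S)-3-[2,4-bis(benzyloxy)-6-bromophenyl]-2-(diphenylmethoxy)-1-[7-(methoxymethoxy)-2,2-diphenyl-1,3-benzodioxol-5-yl]propan-1-ol | COCOc1cc([C@@H](O)[C@@H](OC(c2ccccc2)c2ccccc2)Cc2c(Br)cc(OCc3ccccc3)cc2OCc2ccccc2)cc2OC(c3ccccc3)(c3ccccc3)Oc12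
F4 | step 10 | (2R,3S)-5,7-bis(benzyloxy)-3-(diphenylmethoxy)-2-[7-(methoxymethoxy)-2,2-diphenyl-1,3-benzodioxol-5-yl]-3,4-dihydro-2H-chromene | COCOc1cc([C@H]2Oc3cc(OCc4ccccc4)cc(OCc4ccccc4)c3C[C@@H]2OC(c2ccccc2)c2ccccc2)cc2OC(c3ccccc3)(c3ccccc3)Oc12
F5 | step 10 | 6-[(2R,3S)-5,7-bis(benzyloxy)-3-(diphenylmethoxy)-3,4-dihydro-2H-chromen-2-yl]-2,2-diphenyl-1,3-benzodioxol-4-ol | Oc1cc([C@H]2Oc3cc(OCc4ccccc4)cc(OCc4ccccc4)c3C[C@@H]2OC(c2ccccc2)c2ccccc2)cc2OC(c3ccccc3)(c3ccccc3)Oc12
F6 | step 10 | 6-[(2R,3S)-5,7-bis(benzyloxy)-3-(diphenylmethoxy)-3,4-dihydro-2H-chromen-2-yl]-2,2-diphenyl-1,3-benzodioxol-4-yl 3,4,5-tris(benzyloxy)benzoate | O=C(Oc1cc([C@H]2Oc3cc(OCc4ccccc4)cc(OCc4ccccc4)c3C[C@@H]2OC(c2ccccc2)c2ccccc2)cc2OC(c3ccccc3)(c3ccccc3)Oc12)c1cc(OCc2ccccc2)c(OCc2ccccc2)c(OCc2ccccc2)c1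
F7 | step 9 | (E)-3-[2,4-bis(benzyloxy)-6-bromophenyl]-1-[7-(methoxymethoxy)-2,2-diphenyl-1,3-benzodioxol-5-yl]prop-2-en-1-one | O=C(/C=C/c1c(Br)cc(OCc2ccccc2)cc1OCc1ccccc1)c1cc(OCOC)c2OC(c3ccccc3)(c3ccccc3)Oc2c1
F8 | step 13 | tert-butyl{[(2R,3S)-5,7-bis(benzyloxy)-2-[7-(methoxymethoxy)-2,2-diphenyl-1,3-benzodioxol-5-yl]-3,4-dihydro-2H-chromen-3-yl]oxy}dimethylsilane | COCOc1cc([C@H]2Oc3cc(OCc4ccccc4)cc(OCc4ccccc4)c3C[C@@H]2O[Si](C)(C)C(C)(C)C)cc2OC(c3ccccc3)(c3ccccc3)Oc12
F9 | step 13 | 6-[(2R,3S)-5,7-bis(benzyloxy)-3-[(tert-butyldimethylsilyl)oxy]-3,4-dihydro-2H-chromen-2-yl]-2,2-diphenyl-1,3-benzodioxol-4-ol | Oc1cc([C@H]2Oc3cc(OCc4ccccc4)cc(OCc4ccccc4)c3C[C@@H]2O[Si](C)(C)C(C)(C)C)cc2OC(c3ccccc3)(c3ccccc3)Oc12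
F10 | step 13 | 6-[(2R,3S)-5,7-bis(benzyloxy)-3-[(tert-butyldimethylsilyl)oxy]-3,4-dihydro-2H-chromen-2-yl]-2,2-diphenyl-1,3-benzodioxol-4-yl 3,4,5-tris(benzyloxy)benzoate | O=C(Oc1cc([C@H]2Oc3cc(OCc4ccccc4)cc(OCc4ccccc4)c3C[C@@H]2O[Si](C)(C)C(C)(C)C)cc2OC(c3ccccc3)(c3ccccc3)Oc12)c1cc(OCc2ccccc2)c(OCc2ccccc2)c(OCc2ccccc2)c1
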